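**Plan**

Feature: in ring B (B1 carries the propyl chain, B2 H, B3 and B4 OH, B5 and B6 prenyl) the catechol edge B3–B4 is the double enol of a cyclohex-4-ene-1,2-dione. The B6=B1 bond of that dione lies where a [4+2] cycloaddition leaves its alkene.
Cuts: B2–B3 and B4–B5 (diene B5=B6–B1=B2 plus the two-carbon, two-oxygen dienophile vinylene carbonate). Then B6–B1 (alkenyl–alkenyl coupling), the two alkyne–CH2 bonds of a symmetric diprenylacetylene, the allylic CH2–CH2 bond next to B1, and the ring A–CH2 bond.
Forward: ring A is bought and extended by two carbons, then by three. Diprenylacetylene is made in one operation, the halves are joined at B6–B1, and ring B is closed, aromatised and the ring A phenol released.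
Stereochemistry: the target is achiral. Only the E geometry at B5=B6 matters (syn hydrozirconation, coupling with retention), and the three racemic stereocentres of the cycloadduct vanish on aromatisation.

Key step: step 7

Remark: racemic compounds are drawn as one enantiomer. The ring A phenol is carried as its triisopropylsilyl ether because it must survive organometallic reagents, prolonged heating, K2CO3/MeOH and activated DMSO.

**Step 1**
Reactants: 1 4-bromo-3-methoxyphenol
Product: 2 (4-bromo-3-methoxyphenoxy)triisopropylsilane
Conditions: TIPSCl, imidazole, DMF, rt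
Reagents that add atoms: triisopropylsilyl chloride, CC(C)[Si](Cl)(C(C)C)C(C)C
Why: Imidazole-promoted O-silylation of a phenol is routine, and the bulky silyl ether is stable to every later reagent up to the final fluoride treatment.

**Step 2**
Reactants: 2 (4-bromo-3-methoxyphenoxy)triisopropylsilane; 3 ethylene oxide
Product: 5 2-[2-methoxy-4-(triisopropylsilyloxy)phenyl]ethanol, via aryllithium 4 (not isolated)
Conditions: n-BuLi, THF, −78 °C; 3 (THF solution, excess), −78 °C → rt; H2O
Reagents that add atoms: none
Why: Bromine–lithium exchange next to a coordinating methoxy group is fast at low temperature, and the aryllithium opens the unhindered epoxide by SN2 attack to add the first two chain carbons.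

**Step 3**
Reactants: 5 2-[2-methoxy-4-(triisopropylsilyloxy)phenyl]ethanol
Product: 6 [4-(2-bromoethyl)-3-methoxyphenoxy]triisopropylsilane
Conditions: CBr4, PPh3, CH2Cl2, 0 °C
Reagents that add atoms: carbon tetrabromide, BrC(Br)(Br)Br
Why: The Appel reaction converts a primary alcohol into the bromide under neutral conditions that leave the aryl silyl ether and the methyl ether untouched.

**Step 4**
Reactants: 6 [4-(2-bromoethyl)-3-methoxyphenoxy]triisopropylsilane; 7 2,3-dibromopropene
Product: 9 [4-(4-bromopent-4-enyl)-3-methoxyphenoxy]triisopropylsilane, via arylethyl Grignard reagent 8 (not isolated)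
Conditions: Mg, THF, 40 °C; then 7, THF, 0 °C → rt
Reagents that add atoms: none
Why: Primary alkyl Grignard reagents displace the allylic bromide of 2,3-dibromopropene (classical allylic substitution, in which direct and transposed attack give the same product) while the vinylic C–Br bond stays intact, so the three-carbon chain is completed and B1 and B2 are installed.

**Step 5**
Reactants: 10 acetylene; 11 1-bromo-3-methylbut-2-ene (2 equiv)
Product: 13 2,9-dimethyldeca-2,8-dien-5-yne, via ethynediylbis(magnesium bromide) 12 (not isolated)
Conditions: EtMgBr (2 equiv), Et2O–THF, 10 (1 equiv, metered), rt → 40 °C; CuCl (10 mol %), 11, 40 °C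
Reagents that add atoms: none
Why: Twofold deprotonation gives the bis-Grignard reagent of acetylene, and CuCl-catalysed alkynyl–allyl coupling should take place at the unhindered primary carbon of prenyl bromide at both ends, giving the symmetric skipped dienyne that holds B5, B6 and both prenyl groups.

**Step 6**
Reactants: 13 2,9-dimethyldeca-2,8-dien-5-yne; 9 [4-(4-bromopent-4-enyl)-3-methoxyphenoxy]triisopropylsilane
Product: 16 [3-methoxy-4-[(5E)-9-methyl-4-methylidene-5-(3-methylbut-2-enyl)deca-5,8-dienyl]phenoxy]triisopropylsilane, via alkenylzirconocene chloride 14 (not isolated), via alkenylzinc chloride 15 (not isolated)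
Conditions: Cp2Zr(H)Cl, THF, rt, dark; ZnCl2 (1 equiv), THF; 9, Pd(PPh3)4 (5 mol %), rt → 45 °C
Reagents that add atoms: none
Why: Hydrozirconation adds H and Zr syn across the alkyne faster than across trisubstituted alkenes (symmetry removes any regiochemical question), transmetalation to zinc makes the hindered alkenyl metal competent for Negishi coupling, and oxidative addition of 9 to zerovalent palladium followed by reductive elimination forms B6–B1 with retention, so the B5 prenyl group ends up E, on the outside of the diene.

**Step 7**
Reactants: 16 [3-methoxy-4-[(5E)-9-methyl-4-methylidene-5-(3-methylbut-2-enyl)deca-5,8-dienyl]phenoxy]triisopropylsilane; 17 vinylene carbonate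
Product: 18 rac-4,5-bis(3-methylbut-2-enyl)-6-{3-[2-methoxy-4-(triisopropylsilyloxy)phenyl]propyl}-3a,4,7,7a-tetrahydro-1,3-benzodioxol-2-one, cis-fused, H-3a, H-4 and H-7a all on one face (endo adduct)
Conditions: 17 (10 equiv), BHT (5 mol %), toluene, sealed tube, 175 °C
Reagents that add atoms: none
Why: The s-cis conformer of 16 and the C=C bond of 17 combine in a concerted, suprafacial–suprafacial [4+2] cycloaddition in which the diene termini B2 (CH2) and B5 (CH) bond to the two oxygen-bearing carbons, creating B2–B3 and B4–B5 together. The closest known reaction type is the thermal Diels–Alder reaction of vinylene carbonate with 2,3-dialkyl- and 1-substituted buta-1,3-dienes, which needs roughly 170–200 °C because the dienophile is only weakly activated. Six-membered ring B closes by intermolecular [4+2] annulation (four atoms from the diene, two from the dienophile), and the five-membered carbonate ring arrives intact and becomes cis-fused. B3 and B4 are cis because the ring-locked alkene geometry is transferred suprafacially, and B5 is set relative to them by the E geometry of B5=B6 together with the endo orientation of the carbonate; the adduct is racemic, and any exo isomer is carried along because all three centres disappear in step 9. No regioselectivity is needed because the dienophile is symmetric, and the required chemoselectivity for the conjugated diene is secured because both prenyl alkenes are isolated and trisubstituted. The inside position at B5 carries only hydrogen, so the s-cis form is reachable and no [1,5]-hydrogen shift can drain the diene, while BHT holds back radical polymerisation of 17.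

**Step 8**
Reactants: 18 cis-fused cyclohexene carbonate
Product: 19 rac-3,4-bis(3-methylbut-2-enyl)-5-{3-[2-methoxy-4-(triisopropylsilyloxy)phenyl]propyl}cyclohex-4-ene-1,2-diol, with OH-1, OH-2 and the C3 prenyl group all cis
Conditions: K2CO3 (0.2 equiv), MeOH, 0 °C → rt
Reagents that add atoms: none
Why: Base-catalysed methanolysis (transesterification) of a five-membered cyclic carbonate is fast and proceeds by acyl–oxygen cleavage, so the stereocentres are untouched and the hindered aryl silyl ether should survive.

**Step 9**
Reactants: 19 all-cis cyclohexene diol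
Product: 21 3,4-bis(3-methylbut-2-enyl)-5-{3-[2-methoxy-4-(triisopropylsilyloxy)phenyl]propyl}benzene-1,2-diol, via cyclohex-4-ene-1,2-dione 20 (not isolated)
Conditions: (COCl)2, DMSO, CH2Cl2, −78 °C; Et3N, −78 °C → rt, argon; aq NaH2PO4
Reagents that add atoms: none
Why: Double Swern oxidation converts vicinal diols into 1,2-diketones without C–C cleavage, and the resulting ene-dione, whose B2 and B5 hydrogens are both allylic and alpha to a carbonyl, should enolise twice under Et3N to the catechol, a known passage from cyclohex-4-ene-1,2-diols to catechols that erases all stereocentres.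

**Step 10**
Reactants: 21 silyl-protected catechol
Product: 22 kazinol J
Conditions: TBAF, AcOH (1:1), THF, 0 °C, argon
Reagents that add atoms: none
Why: Fluoride-induced cleavage of an aryl silyl ether is fast, and the AcOH buffer keeps the medium neither basic enough for aerial oxidation of the catechol nor acidic enough to cyclise the ortho-prenyl phenol to a chroman.

**Compound list**

1 | 4-bromo-3-methoxyphenol | COc1cc(O)ccc1Br | starting material
2 | (4-bromo-3-methoxyphenoxy)triisopropylsilane | COc1cc(O[Si](C(C)C)(C(C)C)C(C)C)ccc1Br | intermediate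
3 | ethylene oxide (oxirane) | C1CO1 | starting material
4 | [2-methoxy-4-(triisopropylsilyloxy)phenyl]lithium | COc1cc(O[Si](C(C)C)(C(C)C)C(C)C)ccc1[Li] | intermediate
5 | 2-[2-methoxy-4-(triisopropylsilyloxy)phenyl]ethanol | COc1cc(O[Si](C(C)C)(C(C)C)C(C)C)ccc1CCO | intermediate
6 | [4-(2-bromoethyl)-3-methoxyphenoxy]triisopropylsilane | COc1cc(O[Si](C(C)C)(C(C)C)C(C)C)ccc1CCBr | intermediate
7 | 2,3-dibromopropene | C=C(Br)CBr | starting material
8 | 2-[2-methoxy-4-(triisopropylsilyloxy)phenyl]ethylmagnesium bromide | COc1cc(O[Si](C(C)C)(C(C)C)C(C)C)ccc1CC[Mg]Br | intermediate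
9 | [4-(4-bromopent-4-enyl)-3-methoxyphenoxy]triisopropylsilane | COc1cc(O[Si](C(C)C)(C(C)C)C(C)C)ccc1CCCC(Br)=C | intermediate
10 | acetylene | C#C | starting material
11 | 1-bromo-3-methylbut-2-ene (prenyl bromide) | CC(C)=CCBr | starting material
12 | ethynediylbis(magnesium bromide) | Br[Mg]C#C[Mg]Br | intermediate
13 | 2,9-dimethyldeca-2,8-dien-5-yne | CC(C)=CCC#CCC=C(C)C | intermediate
14 | chlorobis(cyclopentadienyl)[(5E)-2,9-dimethyldeca-2,5,8-trien-5-yl]zirconium (Cp rings written sigma-bound in the SMILES) | CC(C)=CC/C=C(\CC=C(C)C)[Zr](Cl)(C1C=CC=C1)C1C=CC=C1 | intermediate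
15 | chloro[(5E)-2,9-dimethyldeca-2,5,8-trien-5-yl]zinc | CC(C)=CC/C=C(\CC=C(C)C)[Zn]Cl | intermediate
16 | [3-methoxy-4-[(5E)-9-methyl-4-methylidene-5-(3-methylbut-2-enyl)deca-5,8-dienyl]phenoxy]triisopropylsilane | CC(C)=CC/C=C(\CC=C(C)C)C(=C)CCCc1ccc(O[Si](C(C)C)(C(C)C)C(C)C)cc1OC | intermediate
17 | vinylene carbonate (1,3-dioxol-2-one) | O=C1OC=CO1 | starting material
18 | rac-4,5-bis(3-methylbut-2-enyl)-6-{3-[2-methoxy-4-(triisopropylsilyloxy)phenyl]propyl}-3a,4,7,7a-tetrahydro-1,3-benzodioxol-2-one, all-cis endo adduct | O=C1O[C@@H]2CC(CCCc3ccc(O[Si](C(C)C)(C(C)C)C(C)C)cc3OC)=C(CC=C(C)C)[C@H](CC=C(C)C)[C@@H]2O1 | intermediate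
19 | rac-3,4-bis(3-methylbut-2-enyl)-5-{3-[2-methoxy-4-(triisopropylsilyloxy)phenyl]propyl}cyclohex-4-ene-1,2-diol, all-cis | O[C@@H]1CC(CCCc2ccc(O[Si](C(C)C)(C(C)C)C(C)C)cc2OC)=C(CC=C(C)C)[C@H](CC=C(C)C)[C@@H]1O | intermediate
20 | rac-3,4-bis(3-methylbut-2-enyl)-5-{3-[2-methoxy-4-(triisopropylsilyloxy)phenyl]propyl}cyclohex-4-ene-1,2-dione | O=C1CC(CCCc2ccc(O[Si](C(C)C)(C(C)C)C(C)C)cc2OC)=C(CC=C(C)C)[C@H](CC=C(C)C)C1=O | intermediate
21 | 3,4-bis(3-methylbut-2-enyl)-5-{3-[2-methoxy-4-(triisopropylsilyloxy)phenyl]propyl}benzene-1,2-diol | COc1cc(O[Si](C(C)C)(C(C)C)C(C)C)ccc1CCCc1cc(O)c(O)c(CC=C(C)C)c1CC=C(C)C | intermediate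
22 | kazinol J | COc1cc(O)ccc1CCCc1cc(O)c(O)c(CC=C(C)C)c1CC=C(C)C | target

Total step count: 10. Longest linear sequence: 9 steps (steps 1–4 and 6–10); step 5 is the only branch.

**Steps most likely to fail**

**Step 7 is the greatest risk.**
- What may go wrong: the cycloaddition may be too slow at temperatures the diene tolerates. The dienophile is weakly activated and the 1,2,3-trisubstituted diene pays a steric price for the s-cis form, so polymerisation of the dienophile or thermal isomerisation of the skipped dienes could outrun ring closure.
- Fallback: it sets out from 16 and uses a dienophile with a lower LUMO that is already at the dione oxidation level.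
- Ethylene carbonate is photochlorinated (Cl2, light) to tetrachloroethylene carbonate F1, and zinc dechlorination gives dichlorovinylene carbonate F2.
- Heating F2 with 16 in toluene at about 130 °C should form the same B2–B3 and B4–B5 bonds and give the dichloro carbonate adduct F3.
- Hydrolysis of F3 in aqueous THF buffered with NaHCO3 collapses both chloro-carbonate carbons to ketones. This gives 20, which enolises, and the route is rejoined at 21 with steps 8 and 9 omitted.

**Step 9 is the second risk.**
- What may go wrong: oxidation may stall at the ketol stage, followed by loss of water to a monophenol. The nascent catechol may be captured by excess activated DMSO (methylthiomethylation), or electrophilic chlorination of the prenyl alkenes may occur.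
- Fallback: it sets out from 19 and oxidises deliberately past the catechol, then returns by reduction.
- 2-Iodoxybenzoic acid in DMSO at rt takes vicinal diols to diketones without cleavage and oxidises the catechol formed by enolisation on to the ortho-quinone F4.
- Crude F4 is shaken at once with aqueous Na2S2O4 in EtOAc, which reduces it to 21, where the route is rejoined.

**Step 6 is the third risk.**
- What may go wrong: transmetalation and coupling of the hindered, alpha-substituted alkenyl metal may be slow. That would allow protodemetalation, homocoupling, erosion of alkene geometry or palladium hydride migration along the skipped dienes.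
- Fallback: it sets out from 13 and 9 and reverses the roles of the partners, so the hindered half is the electrophile and both halves are isolated and purified.
- Hydrozirconation of 13 to 14 followed by I2 gives (5E)-5-iodo-2,9-dimethyldeca-2,5,8-triene F5.
- Miyaura borylation of 9 (B2pin2, PdCl2(PPh3)2, PPh3, KOPh, toluene, 50 °C) gives the alkenyl pinacol boronate F6.
- Suzuki–Miyaura coupling of F5 with F6 (PdCl2(dppf), aq K3PO4, THF, 40 °C) should return to the route at 16.

**Further compounds**

F1 | step 7 | tetrachloroethylene carbonate (4,4,5,5-tetrachloro-1,3-dioxolan-2-one) | O=C1OC(Cl)(Cl)C(Cl)(Cl)O1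
F2 | step 7 | dichlorovinylene carbonate (4,5-dichloro-1,3-dioxol-2-one) | O=C1OC(Cl)=C(Cl)O1
F3 | step 7 | rac-3a,7a-dichloro-4,5-bis(3-methylbut-2-enyl)-6-{3-[2-methoxy-4-(triisopropylsilyloxy)phenyl]propyl}-3a,4,7,7a-tetrahydro-1,3-benzodioxol-2-one, cis-fused, carbonate oxygens cis to the C4 prenyl group | O=C1O[C@]2(Cl)CC(CCCc3ccc(O[Si](C(C)C)(C(C)C)C(C)C)cc3OC)=C(CC=C(C)C)[C@H](CC=C(C)C)[C@]2(Cl)O1
F4 | step 9 | 3,4-bis(3-methylbut-2-enyl)-5-{3-[2-methoxy-4-(triisopropylsilyloxy)phenyl]propyl}cyclohexa-3,5-diene-1,2-dione | COc1cc(O[Si](C(C)C)(C(C)C)C(C)C)ccc1CCCC1=CC(=O)C(=O)C(CC=C(C)C)=C1CC=C(C)C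
F5 | step 6 | (5E)-5-iodo-2,9-dimethyldeca-2,5,8-triene | CC(C)=CC/C=C(\CC=C(C)C)I
F6 | step 6 | [3-methoxy-4-[4-(4,4,5,5-tetramethyl-1,3,2-dioxaborolan-2-yl)pent-4-enyl]phenoxy]triisopropylsilane | COc1cc(O[Si](C(C)C)(C(C)C)C(C)C)ccc1CCCC(=C)B1OC(C)(C)C(C)(C)O1
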